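A direct plan would build the furan last. A bis(methoxymethyl)-protected aryl vinyl carbinol would be etherified with 2,3-dibromopropene, and the vinyl bromide lithiated and acylated to enone A1. The ketone would be reduced and esterified to diene A2. Ring-closing metathesis to dihydrofuran A3, dehydrogenation to furan A4 and deprotection would follow. Its weakest steps would be:
- the lithiation–acylation, because a 2-lithioallyl ether can expel its alkoxide to give an allene, and A1 is a ready Michael acceptor;
- the asymmetric reduction of A1, because its two flanks (a CH2 group and a 1,1-disubstituted vinyl group) differ little in size, so facial control would be unsure;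
- the dehydrogenation of A3 beside an electron-rich arene, with protection and deprotection adding length only.

The route rests on the bond between furan C5 and the benzene ring, made by direct C–H addition of an intact 3-substituted furan to 1,4-benzoquinone. The step exploits two features of the target: the reduced quinone is the 2,5-dihydroxyphenyl ring itself and its four CH positions are equivalent, and furan C5 is the only α-position not flanked by the branched side chain at C3. In one operation it would give the unprotected 2-aryl-4-alkylfuran, so that no organolithium acylation, no ketone reduction, no furan construction or dehydrogenation and no protecting group is needed; the carbinol comes from catalytic allylboration of furan-3-carbaldehyde.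

Key step: step 3

Remark: the facial sense of the phosphoric-acid-catalysed allylboration in step 1 is assumed to follow that of benzaldehyde, for which the (R)-acid gives the (R)-carbinol; the (S)-acid is therefore used.

Step 1
Reactants: 1 furan-3-carbaldehyde; 2 allylboronic acid pinacol ester
Product: 4 (1S)-1-(furan-3-yl)but-3-en-1-ol, via pinacol borate ester 3 (not isolated)
Conditions: (S)-3,3'-bis(2,4,6-triisopropylphenyl)-1,1'-binaphthyl-2,2'-diyl hydrogen phosphate (5 mol %), toluene, −30 °C; then H2O
Reagents that add atoms: none
Why: Brønsted-acid-catalysed allylboration through a closed six-membered chair transition state, in which the chiral phosphoric acid hydrogen-bonds to a boronate oxygen and to the formyl hydrogen, so that the (S)-acid should direct the allyl group to the Si face of the aldehyde and set the (S)-carbinol, and water then cleaves the B–O bond of borate 3.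

Step 2
Reactants: 4 (1S)-1-(furan-3-yl)but-3-en-1-ol; 5 3-methylbut-2-enoic acid
Product: 6 (1S)-1-(furan-3-yl)but-3-enyl 3-methylbut-2-enoate
Conditions: DCC (1.5 equiv), 4-(dimethylamino)pyridine (0.2 equiv), CH2Cl2, 0 °C to rt
Reagents that add atoms: none
Why: Steglich esterification acylates the furylic carbinol at oxygen without touching its C–O bond, so the (S) configuration is retained, and it avoids the ketene pathway by which the acid chloride with amine bases gives the deconjugated ester.

Step 3
Reactants: 6 (1S)-1-(furan-3-yl)but-3-enyl 3-methylbut-2-enoate; 7 1,4-benzoquinone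
Product: 9 (1S)-1-[5-(2,5-dihydroxyphenyl)furan-3-yl]but-3-enyl 3-methylbut-2-enoate, via furylbenzoquinone 8 (not isolated)
Conditions: 1,4-benzoquinone (2.5 equiv), Sc(OTf)3 (10 mol %), CH3CN, −20 °C to rt, argon; then aq Na2S2O4, EtOAc
Reagents that add atoms: none
Why: Sc(OTf)3 binds a quinone carbonyl and the furan attacks the activated enone carbon through C5, the σ-complex loses the C5 proton to restore the furan and the enedione adduct enolises to the hydroquinone, and the part that the excess quinone oxidises to quinone 8 is returned to 9 by dithionite. The closest known reaction type is the acid-catalysed substitutive (Friedel–Crafts-type conjugate) addition of furans to p-benzoquinones at the furan α-position. No ring is closed and no stereocentre is created, the (S)-carbinol carbon being a spectator. The step needs site selectivity for C5 over C2 and C4, which the substrate should secure because C4 is a β-position, C2 is flanked by the branched acyloxyalkyl group and the inductive pull of its C–O bond offsets the ortho-activation that a plain alkyl group would give, while the four CH positions of the quinone are equivalent. It also needs chemoselectivity for the furan over the alkenes, secured because only a monosubstituted alkene and a conjugated enoate are present at this stage, the more nucleophilic trisubstituted alkene being introduced afterwards. Double furylation should be held back by the excess of quinone and the low temperature, and the mild Lewis acid should leave the furylic ester un-ionised.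

Step 4
Reactants: 9 (1S)-1-[5-(2,5-dihydroxyphenyl)furan-3-yl]but-3-enyl 3-methylbut-2-enoate; 10 2-methylbut-2-ene
Product: 11 (1S)-1-[5-(2,5-dihydroxyphenyl)furan-3-yl]-4-methylpent-3-enyl 3-methylbut-2-enoate
Conditions: second-generation Grubbs catalyst RuCl2(=CHPh)(H2IMes)(PCy3) (5 mol %), 2-methylbut-2-ene (large excess)–CH2Cl2, 35 °C, sealed tube, argon
Reagents that add atoms: none
Why: Olefin cross-metathesis, in which the ruthenium carbene engages the only monosubstituted alkene and the excess of 2-methylbut-2-ene caps it as the trisubstituted alkene with loss of propene, while the trisubstituted conjugated enoate, the furan, the free phenols and the homoallylic stereocentre should be left untouched.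

**Compound list**

1 | furan-3-carbaldehyde | O=Cc1ccoc1 | starting material
2 | allylboronic acid pinacol ester (4,4,5,5-tetramethyl-2-prop-2-enyl-1,3,2-dioxaborolane) | C=CCB1OC(C)(C)C(C)(C)O1 | starting material
3 | 2-[(1S)-1-(furan-3-yl)but-3-enoxy]-4,4,5,5-tetramethyl-1,3,2-dioxaborolane (not isolated) | C=CC[C@H](OB1OC(C)(C)C(C)(C)O1)c1ccoc1 | intermediate
4 | (1S)-1-(furan-3-yl)but-3-en-1-ol | C=CC[C@H](O)c1ccoc1 | intermediate
5 | 3-methylbut-2-enoic acid | CC(C)=CC(=O)O | starting material
6 | (1S)-1-(furan-3-yl)but-3-enyl 3-methylbut-2-enoate | C=CC[C@H](OC(=O)C=C(C)C)c1ccoc1 | intermediate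
7 | 1,4-benzoquinone | O=C1C=CC(=O)C=C1 | starting material
8 | (1S)-1-[5-(3,6-dioxocyclohexa-1,4-dien-1-yl)furan-3-yl]but-3-enyl 3-methylbut-2-enoate (not isolated) | C=CC[C@H](OC(=O)C=C(C)C)c1coc(C2=CC(=O)C=CC2=O)c1 | intermediate
9 | (1S)-1-[5-(2,5-dihydroxyphenyl)furan-3-yl]but-3-enyl 3-methylbut-2-enoate | C=CC[C@H](OC(=O)C=C(C)C)c1coc(-c2cc(O)ccc2O)c1 | intermediate
10 | 2-methylbut-2-ene | CC=C(C)C | starting material
11 | (1S)-1-[5-(2,5-dihydroxyphenyl)furan-3-yl]-4-methylpent-3-enyl 3-methylbut-2-enoate | CC(C)=CC[C@H](OC(=O)C=C(C)C)c1coc(-c2cc(O)ccc2O)c1 | target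

Total step count: 4. Longest linear sequence: 4.

Steps most likely to fail:

**Step 3.** The addition may lose site selectivity between C5 and C2 of the furan, the Lewis acid may ionise the furylic ester, or the adduct may be furylated a second time. The fallback sets out from 6 and comes back at 11.
- Cross-metathesis of 6 with 2-methylbut-2-ene (second-generation Grubbs catalyst, CH2Cl2, 35 °C) would give (1S)-1-(furan-3-yl)-4-methylpent-3-enyl 3-methylbut-2-enoate F1. The trisubstituted alkene is put in first because it is inert to the borylation catalyst.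
- Sterically governed C–H borylation of F1 (bis(pinacolato)diboron, [Ir(OMe)(cod)]2, 4,4'-di-tert-butyl-2,2'-bipyridine, THF, rt) should take place at the unhindered α-position C5. It would give (1S)-4-methyl-1-[5-(4,4,5,5-tetramethyl-1,3,2-dioxaborolan-2-yl)furan-3-yl]pent-3-enyl 3-methylbut-2-enoate F2.
- Suzuki–Miyaura coupling of F2 with 2-bromobenzene-1,4-diol (Pd(OAc)2, SPhos, K3PO4, degassed THF–H2O, 40 °C) would give 11.

**Step 4.** The free hydroquinone may deactivate the ruthenium carbene or be oxidised during the long reaction, leaving conversion incomplete. The fallback sets out from 9 and comes back at 11.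
- Acetylation of both phenols (Ac2O, pyridine, rt) would give (1S)-1-[5-(2,5-diacetoxyphenyl)furan-3-yl]but-3-enyl 3-methylbut-2-enoate F3.
- Cross-metathesis of F3 with 2-methylbut-2-ene under the conditions of step 4 would give (1S)-1-[5-(2,5-diacetoxyphenyl)furan-3-yl]-4-methylpent-3-enyl 3-methylbut-2-enoate F4.
- Hydrazinolysis of the two aryl acetates (hydrazine hydrate, THF, 0 °C, argon) would give 11; the aryl esters react far faster than the hindered alkyl enoate.

**Step 1.** Facial selectivity may be insufficient with the small heteroaryl aldehyde. The fallback sets out from 1 and comes back at 4.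
- Addition of allylmagnesium bromide (THF, 0 °C) would give racemic 1-(furan-3-yl)but-3-en-1-ol F5.
- Lipase-catalysed kinetic resolution (Burkholderia cepacia lipase, vinyl acetate, tert-butyl methyl ether, rt) should, by Kazlauskas' rule, acetylate the (R)-enantiomer to (1R)-1-(furan-3-yl)but-3-enyl acetate F6. The unreacted (S)-alcohol 4 would be separated by chromatography.

Further compounds
F1 | step 3 | (1S)-1-(furan-3-yl)-4-methylpent-3-enyl 3-methylbut-2-enoate | CC(C)=CC[C@H](OC(=O)C=C(C)C)c1ccoc1
F2 | step 3 | (1S)-4-methyl-1-[5-(4,4,5,5-tetramethyl-1,3,2-dioxaborolan-2-yl)furan-3-yl]pent-3-enyl 3-methylbut-2-enoate | CC(C)=CC[C@H](OC(=O)C=C(C)C)c1coc(B2OC(C)(C)C(C)(C)O2)c1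
F3 | step 4 | (1S)-1-[5-(2,5-diacetoxyphenyl)furan-3-yl]but-3-enyl 3-methylbut-2-enoate | C=CC[C@H](OC(=O)C=C(C)C)c1coc(-c2cc(OC(C)=O)ccc2OC(C)=O)c1
F4 | step 4 | (1S)-1-[5-(2,5-diacetoxyphenyl)furan-3-yl]-4-methylpent-3-enyl 3-methylbut-2-enoate | CC(C)=CC[C@H](OC(=O)C=C(C)C)c1coc(-c2cc(OC(C)=O)ccc2OC(C)=O)c1
F5 | step 1 | racemic 1-(furan-3-yl)but-3-en-1-ol | C=CCC(O)c1ccoc1
F6 | step 1 | (1R)-1-(furan-3-yl)but-3-enyl acetate | C=CC[C@@H](OC(C)=O)c1ccoc1
A1 | direct plan | 2-[[1-[2,5-bis(methoxymethoxy)phenyl]prop-2-enoxy]methyl]-6-methylhepta-1,5-dien-3-one | CC(C)=CCC(=O)C(=C)COC(C=C)c1cc(OCOC)ccc1OCOC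
A2 | direct plan | (3S)-2-[[1-[2,5-bis(methoxymethoxy)phenyl]prop-2-enoxy]methyl]-6-methylhepta-1,5-dien-3-yl 3-methylbut-2-enoate | CC(C)=CC[C@H](OC(=O)C=C(C)C)C(=C)COC(C=C)c1cc(OCOC)ccc1OCOC
A3 | direct plan | (1S)-1-[5-[2,5-bis(methoxymethoxy)phenyl]-2,5-dihydrofuran-3-yl]-4-methylpent-3-enyl 3-methylbut-2-enoate | CC(C)=CC[C@H](OC(=O)C=C(C)C)C1=CC(c2cc(OCOC)ccc2OCOC)OC1
A4 | direct plan | (1S)-1-[5-[2,5-bis(methoxymethoxy)phenyl]furan-3-yl]-4-methylpent-3-enyl 3-methylbut-2-enoate | CC(C)=CC[C@H](OC(=O)C=C(C)C)c1coc(-c2cc(OCOC)ccc2OCOC)c1
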